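- Plan the next flask. These were the two earlier runs and the choices before me:

| setting | south-east | north-east | flask |
|---|---|---|---|
| starting material | 15 mM | 15 mM | 15 mM |
| gas phase | 1.9 mM (held) | 1.9 mM (held) | 1.9 mM (held) |
| protic impurity | 5 mM | 11 mM | 7.50 mM |
| remark | run made earlier | run made earlier |  |
| time |  |  | 20 min |

| run | time / min | target / % | starting material / % |
|---|---|---|---|
| south-east | 3.00 | 42 | 2 |
| south-east | 6.00 | 43 | 2 |
| south-east | 10.0 | 41 | 1 |
| south-east | 12.0 | 43 | 0 |
| south-east | 15.0 | 42 | 0 |
| north-east | 1.33 | 24 | 42 |
| north-east | 2.50 | 36 | 13 |
| north-east | 5.00 | 40 | 1 |
| north-east | 8.00 | 42 | 0 |
| north-east | 15.0 | 43 | 1 |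

(scatter of a reading: 1.5 percentage points)

- at the start none of the gas phase is in solution

- violet: doubling the transfer coefficient of the gas phase, all else as stated
- amber: doubling the saturation concentration of gas phase, all else as stated

* how much target there is at 20 min, in percent of the starting material charged
* concentration of dissolved gas in solution at 5.0 min, in percent of saturation
* the change that raises the amount of target at 20 min, in percent of the starting material charged most ("none" if none brings more than 2 percentage points) (violet / amber / none)
* amount of target at 20 min, in percent of the starting material charged, after violet

- I left the protic impurity at 7.50 mM, since target ended at 42 % with 5 mM and at 43 % with 11 mM, a difference that the scatter of 1.5 percentage points covers.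
- I then turned to the gas. With 1.9 mM over 15 mM, a solution at saturation held gas for 12.7 % of the charge, and I called this fraction the gas share.
- The north-east run ended with 43 % of target, more than the gas share. So, taking one gas for each target, the solution in that run had to be refilled at least 3.39 times, a lower bound because it counts only the target read at the end.
- I reckoned on about 43 % of target in the new flask, and my choice was amber, which took the gas share to 25.4 %.
- The forecast agreed with me on the target, at 42 %, but differed on the change: none as the best, with 42 % after violet, and it put dissolved gas at 95 % of saturation. It stated its ground: “This assumes the selectivity doesn't depend on gas concentration, which the constant ratio supports.”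
- The flask gave 42.7 % of target at 20 min and dissolved gas at 31.0 % of saturation at 5.0 min. The best change was amber, with a gain of 15 points, while violet gained 12 points and reached 54.4 %.

    gas phase ⇌ dissolved gas, rate k1*(csat - [dissolved gas]) (kL = 0.0690 s⁻¹)
    starting material + dissolved gas → target (k = 29.0 M⁻¹ s⁻¹)
    starting material → side product A (k = 0.00160 s⁻¹)
    starting material + target → side product B (k = 0.990 M⁻¹ s⁻¹)
    dissolved gas + protic impurity → quenched reagent (k = 0.270 M⁻¹ s⁻¹)
    dissolved gas → decomposed reagent (k = 0.150 s⁻¹)

- In this flask, target ended at 42.7 % through two things acting together: starting material met target on the path to side product B, and the gas phase was taken up at a limited pace, with dissolved gas at 21.7 % of saturation at 2.00 min. Each is a part of the loss. Taking away the path to side product B gave 84.3 % of target. A neighbour flask, charged with 9.0 mM of starting material, had a gas share of 21.1 % against 12.7 % here, and it ended with 56.4 % of target.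

The runs stem from a simulated flask for substances that don't exist, noise included.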